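**Strategy.** Ring A is disconnected last, across C4a–C5 and C8–C8a. Its four contiguous carbons C5(OH), C6(OMe), C7(OMe) and C8 are the four carbons of dimethyl squarate, and the fusion bond C4a–C8a is the C=C bond of a 2-aryl-4-pyranone (ring C) that already carries ring B. The precursor is a 4-hydroxy-2,3-dimethoxycyclobutenone bearing the pyranon-3-yl group on its carbinol carbon. On heating it opens to a dienylketene that closes onto the pyranone C–H carbon beside the ring oxygen and aromatises, giving the complete oxygenated benzo ring in one operation. The extra 8-hydroxyl is then removed through its triflate and the 5'-benzyl ether is cleaved.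

Key step: step 8

Remark on the chemistry: compounds 1, 5 and 13 are taken as purchasable; 6, 11, 15 and 17 are racemic (6 and 11 as diastereomer mixtures) and lose their stereocentres later, so no stereocontrol is required.

**Step 1**
Reactants: 1 1-(2,3-dimethoxyphenyl)ethanone
Product: 3 1-(5-hydroxy-2,3-dimethoxyphenyl)ethanone, via aryl pinacol boronate 2 (not isolated)
Conditions: [Ir(OMe)(cod)]2 (1.5 mol%), 4,4'-di-tert-butyl-2,2'-bipyridine (3 mol%), B2pin2, THF, 80 °C; then KHSO5 (as Oxone), acetone/H2O, rt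
Reagents that add atoms: potassium peroxymonosulfate, [K+].[O-]S(=O)(=O)OO
Why: Iridium-catalysed aromatic C–H borylation is sterically governed and should select C5, the only ring C–H without an ortho substituent, and the boronate is oxidised in the same pot to the phenol at that carbon (one-pot C–H borylation/oxidation).

**Step 2**
Reactants: 3 1-(5-hydroxy-2,3-dimethoxyphenyl)ethanone
Product: 4 1-(5-benzyloxy-2,3-dimethoxyphenyl)ethanone
Conditions: BnBr, K2CO3, DMF, rt
Reagents that add atoms: benzyl bromide, BrCc1ccccc1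
Why: Williamson ether synthesis on the phenoxide; carbonate is too weak a base to alkylate the methyl ketone.

**Step 3**
Reactants: 5 methyl (E)-3-methoxyacrylate
Product: 7 methyl (Z)-2-iodo-3-methoxyacrylate, via acetoxy iodo adduct 6 (not isolated)
Conditions: N-iodosuccinimide, AcOH, CH2Cl2, rt, dark; then Et3N, 0 °C to rt
Reagents that add atoms: N-iodosuccinimide, O=C1CCC(=O)N1I
Why: Electrophilic iodination of the enol ether at its α-carbon with capture by acetate, then base-induced loss of acetic acid, should restore the conjugated alkene with methoxy trans to the ester, which is the Z iodide (iodination–elimination of a β-alkoxyacrylate).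

**Step 4**
Reactants: 7 methyl (Z)-2-iodo-3-methoxyacrylate
Product: 8 (Z)-2-iodo-3-methoxyacrylic acid
Conditions: LiOH·H2O, THF/H2O, 0 °C to rt; then 1 M HCl to pH 2–3, 0 °C
Reagents that add atoms: lithium hydroxide, [Li+].[OH-]
Why: Ester saponification; the vinylogous carbonate character of the β-methoxyacrylate makes the enol ether carbon a poor acceptor, so hydroxide should attack the ester carbonyl and the alkene geometry is kept.

**Step 5**
Reactants: 8 (Z)-2-iodo-3-methoxyacrylic acid; 4 1-(5-benzyloxy-2,3-dimethoxyphenyl)ethanone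
Product: 10 (Z)-1-(5-benzyloxy-2,3-dimethoxyphenyl)-4-iodo-5-methoxypent-4-ene-1,3-dione, via acid chloride 9 (not isolated)
Conditions: 8, (COCl)2, DMF (cat.), CH2Cl2, 0 °C to rt, evaporate; 4, LiN(SiMe3)2 (2.2 equiv), THF, −78 °C, then crude 9, −78 to −20 °C; aq. NH4Cl
Reagents that add atoms: none
Why: Claisen-type C-acylation of a preformed lithium enolate by an acid chloride, in which the second equivalent of base converts the more acidic β-diketone into its enolate and so prevents proton transfer and double acylation.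

**Step 6**
Reactants: 10 (Z)-1-(5-benzyloxy-2,3-dimethoxyphenyl)-4-iodo-5-methoxypent-4-ene-1,3-dione
Product: 12 2-(5-benzyloxy-2,3-dimethoxyphenyl)-5-iodo-4H-pyran-4-one, via cyclic methoxy acetal 11 (not isolated)
Conditions: CF3CO2H, CH2Cl2, 0 °C to rt
Reagents that add atoms: none
Why: Acid-catalysed 6-endo oxa-Michael addition of the enol oxygen to the methoxyvinyl carbon, then loss of methanol from the cyclic acetal, gives the 4-pyranone (addition–elimination pyranone synthesis from a β-methoxyenone); the alkene geometry is irrelevant because that carbon is sp3 in between.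

**Step 7**
Reactants: 12 2-(5-benzyloxy-2,3-dimethoxyphenyl)-5-iodo-4H-pyran-4-one; 13 dimethyl squarate
Product: 15 4-[6-(5-benzyloxy-2,3-dimethoxyphenyl)-4-oxo-4H-pyran-3-yl]-4-hydroxy-2,3-dimethoxycyclobut-2-en-1-one (racemic), via pyranonylmagnesium chloride 14 (not isolated)
Conditions: i-PrMgCl·LiCl (1.05 equiv), THF, −78 °C, 20 min; cannulate into 13 (1.3 equiv), THF, −78 °C; aq. NH4Cl at −78 °C
Reagents that add atoms: none
Why: Iodine–magnesium exchange of an alkenyl iodide flanked by a carbonyl is fast at low temperature, and the resulting alkenylmagnesium should add 1,2 to one of the two equivalent, strongly electrophilic squarate carbonyls (Grignard addition to a squaric ester); the carbinol centre forms racemic and is erased in step 8.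

**Step 8**
Reactants: 15 4-[6-(5-benzyloxy-2,3-dimethoxyphenyl)-4-oxo-4H-pyran-3-yl]-4-hydroxy-2,3-dimethoxycyclobut-2-en-1-one
Product: 18 2-(5-benzyloxy-2,3-dimethoxyphenyl)-5,8-dihydroxy-6,7-dimethoxy-4H-chromen-4-one, via dienylketene 16 (not isolated), via 8aH-dienone 17 (not isolated)
Conditions: degassed toluene (0.01 M), 110 °C, argon
Reagents that add atoms: none
Why: Heating cleaves the cyclobutenone C1–C4 bond by conrotatory 4π electrocyclic opening to a dienylketene in which the hydroxyl, the stronger donor, turns outward, so the pyranonyl group lies cis to the ketene. The ketene C=C, the C(OMe)=C(OH) alkene and the pyranone C=C next to the attachment point then form a cis-hexatriene that closes by thermal disrotatory 6π electrocyclization, bonding the ketene carbon to the pyranone C–H carbon beside the ring oxygen (C8–C8a) and creating the six-membered carbocycle, ring A, fused to ring C. Enolisation of the 8aH-dienone with loss of that hydrogen gives the aromatic 5,8-hydroquinone. The closest known reaction type is the thermal ring expansion of squarate-derived 4-aryl- and 4-alkenyl-4-hydroxycyclobutenones to hydroquinones (Moore rearrangement). No stereocentre survives, since the carbinol carbon of 15 and the transient C8a centre of 17 both become sp2. The step needs outward torquoselectivity of the hydroxyl, secured by its donor character, and closure at the correct terminus, secured because the only alkene carbon flanking the attachment point is the C–H carbon (the other neighbour is the ring carbonyl carbon), while the weak aromaticity of the pyranone lets its C=C bond react as an alkene.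

**Step 9**
Reactants: 18 2-(5-benzyloxy-2,3-dimethoxyphenyl)-5,8-dihydroxy-6,7-dimethoxy-4H-chromen-4-one
Product: 19 2-(5-benzyloxy-2,3-dimethoxyphenyl)-5-hydroxy-6,7-dimethoxy-4-oxo-4H-chromen-8-yl trifluoromethanesulfonate
Conditions: Tf2O (1.05 equiv), pyridine, CH2Cl2, −40 to 0 °C, argon
Reagents that add atoms: trifluoromethanesulfonic anhydride, O=S(=O)(OS(=O)(=O)C(F)(F)F)C(F)(F)F
Why: O-sulfonylation of a phenol; the 5-hydroxyl is held in a hydrogen bond to the C4 carbonyl and is much less nucleophilic, so one equivalent of anhydride at low temperature should react only at the free 8-hydroxyl.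

**Step 10**
Reactants: 19 2-(5-benzyloxy-2,3-dimethoxyphenyl)-5-hydroxy-6,7-dimethoxy-4-oxo-4H-chromen-8-yl trifluoromethanesulfonate
Product: 20 2-(5-benzyloxy-2,3-dimethoxyphenyl)-5-hydroxy-6,7-dimethoxy-4H-chromen-4-one
Conditions: Pd(OAc)2 (5 mol%), 1,3-bis(diphenylphosphino)propane (6 mol%), HCO2H, Et3N, DMF, 80 °C
Reagents that add atoms: none
Why: Palladium-catalysed reduction of an aryl triflate by formate (oxidative addition of zerovalent palladium into the C8–O bond, formate exchange, loss of CO2, reductive elimination of the C–H bond); this homogeneous hydride source leaves the benzyl ether, the free phenol and the pyranone alkene alone.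

**Step 11**
Reactants: 20 2-(5-benzyloxy-2,3-dimethoxyphenyl)-5-hydroxy-6,7-dimethoxy-4H-chromen-4-one
Product: 21 5-hydroxy-2-(5-hydroxy-2,3-dimethoxyphenyl)-6,7-dimethoxy-4H-chromen-4-one
Conditions: H2 (1 atm), 10% Pd/C, EtOAc/MeOH, rt
Reagents that add atoms: none
Why: Heterogeneous hydrogenolysis of the benzylic C–O bond; the conjugated chromone alkene and the aryl methyl ethers should not be reduced at ambient pressure and temperature.

**Compound list**
1 | 1-(2,3-dimethoxyphenyl)ethanone | CC(=O)c1cccc(OC)c1OC | starting material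
2 | 1-[2,3-dimethoxy-5-(4,4,5,5-tetramethyl-1,3,2-dioxaborolan-2-yl)phenyl]ethanone | CC(=O)c1cc(B2OC(C)(C)C(C)(C)O2)cc(OC)c1OC | intermediate
3 | 1-(5-hydroxy-2,3-dimethoxyphenyl)ethanone | CC(=O)c1cc(O)cc(OC)c1OC | intermediate
4 | 1-(5-benzyloxy-2,3-dimethoxyphenyl)ethanone | CC(=O)c1cc(OCc2ccccc2)cc(OC)c1OC | intermediate
5 | methyl (E)-3-methoxyacrylate | CO/C=C/C(=O)OC | starting material
6 | methyl 3-acetoxy-2-iodo-3-methoxypropanoate (racemic, mixture of diastereomers) | COC(OC(C)=O)C(I)C(=O)OC | intermediate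
7 | methyl (Z)-2-iodo-3-methoxyacrylate | CO/C=C(\I)C(=O)OC | intermediate
8 | (Z)-2-iodo-3-methoxyacrylic acid | CO/C=C(\I)C(=O)O | intermediate
9 | (Z)-2-iodo-3-methoxyacryloyl chloride | CO/C=C(\I)C(=O)Cl | intermediate
10 | (Z)-1-(5-benzyloxy-2,3-dimethoxyphenyl)-4-iodo-5-methoxypent-4-ene-1,3-dione | CO/C=C(\I)C(=O)CC(=O)c1cc(OCc2ccccc2)cc(OC)c1OC | intermediate
11 | 6-(5-benzyloxy-2,3-dimethoxyphenyl)-3-iodo-2-methoxy-2,3-dihydro-4H-pyran-4-one (racemic, mixture of diastereomers) | COC1OC(=CC(=O)C1I)c1cc(OCc2ccccc2)cc(OC)c1OC | intermediate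
12 | 2-(5-benzyloxy-2,3-dimethoxyphenyl)-5-iodo-4H-pyran-4-one | O=c1cc(-c2cc(OCc3ccccc3)cc(OC)c2OC)occ1I | intermediate
13 | dimethyl squarate (3,4-dimethoxycyclobut-3-ene-1,2-dione) | COC1=C(OC)C(=O)C1=O | starting material
14 | [6-(5-benzyloxy-2,3-dimethoxyphenyl)-4-oxo-4H-pyran-3-yl]magnesium chloride | O=c1cc(-c2cc(OCc3ccccc3)cc(OC)c2OC)occ1[Mg]Cl | intermediate
15 | 4-[6-(5-benzyloxy-2,3-dimethoxyphenyl)-4-oxo-4H-pyran-3-yl]-4-hydroxy-2,3-dimethoxycyclobut-2-en-1-one (racemic) | COC1=C(OC)C(O)(c2coc(-c3cc(OCc4ccccc4)cc(OC)c3OC)cc2=O)C1=O | intermediate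
16 | (Z)-4-[6-(5-benzyloxy-2,3-dimethoxyphenyl)-4-oxo-4H-pyran-3-yl]-4-hydroxy-2,3-dimethoxybuta-1,3-dien-1-one (hydroxyl trans to the ketene-bearing carbon) | O=C=C(OC)/C(OC)=C(/O)c1coc(-c2cc(OCc3ccccc3)cc(OC)c2OC)cc1=O | intermediate
17 | 2-(5-benzyloxy-2,3-dimethoxyphenyl)-5-hydroxy-6,7-dimethoxy-8aH-chromene-4,8-dione (racemic) | COC1=C(OC)C(O)=C2C(=O)C=C(c3cc(OCc4ccccc4)cc(OC)c3OC)OC2C1=O | intermediate
18 | 2-(5-benzyloxy-2,3-dimethoxyphenyl)-5,8-dihydroxy-6,7-dimethoxy-4H-chromen-4-one | COc1cc(OCc2ccccc2)cc(-c2cc(=O)c3c(O)c(OC)c(OC)c(O)c3o2)c1OC | intermediate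
19 | 2-(5-benzyloxy-2,3-dimethoxyphenyl)-5-hydroxy-6,7-dimethoxy-4-oxo-4H-chromen-8-yl trifluoromethanesulfonate | COc1cc(OCc2ccccc2)cc(-c2cc(=O)c3c(O)c(OC)c(OC)c(OS(=O)(=O)C(F)(F)F)c3o2)c1OC | intermediate
20 | 2-(5-benzyloxy-2,3-dimethoxyphenyl)-5-hydroxy-6,7-dimethoxy-4H-chromen-4-one | COc1cc(OCc2ccccc2)cc(-c2cc(=O)c3c(O)c(OC)c(OC)cc3o2)c1OC | intermediate
21 | 5-hydroxy-2-(5-hydroxy-2,3-dimethoxyphenyl)-6,7-dimethoxy-4H-chromen-4-one | COc1cc(O)cc(-c2cc(=O)c3c(O)c(OC)c(OC)cc3o2)c1OC | target

**Totals.** Total step count: 11. Longest linear sequence: 9 steps (5 to 21 through steps 3–11; the branch from 1 through steps 1, 2 and 5–11 is equally long).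

**Steps most likely to fail**

Step 7. The magnesiated pyranone has its ring oxygen trans to magnesium across the same alkene and may fragment by β-elimination to an ynone enolate before it reaches the squarate. The exchange reagent may also add to the pyranone, or the adduct may be attacked a second time. The fallback avoids any pyranonyl carbanion by building ring C onto a bought ring A; it sets out from 4 and comes back at the target 21.
- Haloform cleavage of 4 (NaOCl, NaOH, dioxane/H2O) should give 5-benzyloxy-2,3-dimethoxybenzoic acid F1.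
- Oxalyl chloride with catalytic DMF converts it into 5-benzyloxy-2,3-dimethoxybenzoyl chloride F2.
- The dianion of purchased 1-(6-hydroxy-2,3,4-trimethoxyphenyl)ethanone F3 (LiN(SiMe3)2, 3 equiv, THF, −78 °C) is C-acylated by F2 to 1-(5-benzyloxy-2,3-dimethoxyphenyl)-3-(6-hydroxy-2,3,4-trimethoxyphenyl)propane-1,3-dione F4.
- Acid-catalysed cyclodehydration (TsOH cat., toluene, 90 °C) closes ring C to 2-(5-benzyloxy-2,3-dimethoxyphenyl)-5,6,7-trimethoxy-4H-chromen-4-one F5.
- BCl3 with pentamethylbenzene (CH2Cl2, −78 to 0 °C) then removes the carbonyl-chelated 5-O-methyl group and the benzyl group together to give 21.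

Step 8. The dienylketene may be diverted before the 6π closure, either by ring opening with the hydroxyl turned inward and lactonisation to a butenolide or by intermolecular capture of the ketene. The free hydroquinone may also be oxidised to the 5,8-quinone during isolation. The fallback masks the carbinol oxygen before ring expansion so that it can neither trap the ketene nor end up in a quinone; it sets out from 15 and comes back at 20.
- Silylation of 15 (t-BuMe2SiOTf, 2,6-lutidine, CH2Cl2, −78 °C) gives 4-[6-(5-benzyloxy-2,3-dimethoxyphenyl)-4-oxo-4H-pyran-3-yl]-4-(tert-butyldimethylsilyloxy)-2,3-dimethoxycyclobut-2-en-1-one F6.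
- Thermolysis as in step 8 (the known ring expansion of 4-silyloxycyclobutenones to mono-protected hydroquinones) should give 2-(5-benzyloxy-2,3-dimethoxyphenyl)-5-(tert-butyldimethylsilyloxy)-8-hydroxy-6,7-dimethoxy-4H-chromen-4-one F7.
- Triflation of its only free hydroxyl gives 2-(5-benzyloxy-2,3-dimethoxyphenyl)-5-(tert-butyldimethylsilyloxy)-6,7-dimethoxy-4-oxo-4H-chromen-8-yl trifluoromethanesulfonate F8.
- Formate reduction as in step 10 gives 2-(5-benzyloxy-2,3-dimethoxyphenyl)-5-(tert-butyldimethylsilyloxy)-6,7-dimethoxy-4H-chromen-4-one F9.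
- Bu4NF in THF removes the silyl group to give 20.

Step 9. Sulfonylation may spill over to the chelated 5-hydroxyl, or the electron-rich hydroquinone may be oxidised before it is acylated. The fallback replaces the sulfonate by a heteroaryl ether formed under carbonate, where only the non-chelated hydroxyl ionises, and merges deoxygenation with debenzylation; it sets out from 18 and comes back at the target 21.
- Nucleophilic aromatic substitution of 5-chloro-1-phenyl-1H-tetrazole by the 8-phenoxide (K2CO3, DMF, 50 °C, argon) should give 2-(5-benzyloxy-2,3-dimethoxyphenyl)-5-hydroxy-6,7-dimethoxy-8-[(1-phenyl-1H-tetrazol-5-yl)oxy]-4H-chromen-4-one F10.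
- Hydrogenolysis (H2, 3 atm, Pd/C, EtOH/THF, 40 °C) cleaves the aryl C8–O bond of the tetrazolyl ether and the benzyl ether in one operation to give 21.

**Further compounds**
F1 | step 7 | 5-benzyloxy-2,3-dimethoxybenzoic acid | OC(=O)c1cc(OCc2ccccc2)cc(OC)c1OC
F2 | step 7 | 5-benzyloxy-2,3-dimethoxybenzoyl chloride | O=C(Cl)c1cc(OCc2ccccc2)cc(OC)c1OC
F3 | step 7 | 1-(6-hydroxy-2,3,4-trimethoxyphenyl)ethanone (bought) | CC(=O)c1c(O)cc(OC)c(OC)c1OC
F4 | step 7 | 1-(5-benzyloxy-2,3-dimethoxyphenyl)-3-(6-hydroxy-2,3,4-trimethoxyphenyl)propane-1,3-dione | COc1cc(O)c(C(=O)CC(=O)c2cc(OCc3ccccc3)cc(OC)c2OC)c(OC)c1OC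
F5 | step 7 | 2-(5-benzyloxy-2,3-dimethoxyphenyl)-5,6,7-trimethoxy-4H-chromen-4-one | COc1cc(OCc2ccccc2)cc(-c2cc(=O)c3c(OC)c(OC)c(OC)cc3o2)c1OC
F6 | step 8 | 4-[6-(5-benzyloxy-2,3-dimethoxyphenyl)-4-oxo-4H-pyran-3-yl]-4-(tert-butyldimethylsilyloxy)-2,3-dimethoxycyclobut-2-en-1-one (racemic) | CC(C)(C)[Si](C)(C)OC1(c2coc(-c3cc(OCc4ccccc4)cc(OC)c3OC)cc2=O)C(=O)C(OC)=C1OC
F7 | step 8 | 2-(5-benzyloxy-2,3-dimethoxyphenyl)-5-(tert-butyldimethylsilyloxy)-8-hydroxy-6,7-dimethoxy-4H-chromen-4-one | COc1cc(OCc2ccccc2)cc(-c2cc(=O)c3c(O[Si](C)(C)C(C)(C)C)c(OC)c(OC)c(O)c3o2)c1OC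
F8 | step 8 | 2-(5-benzyloxy-2,3-dimethoxyphenyl)-5-(tert-butyldimethylsilyloxy)-6,7-dimethoxy-4-oxo-4H-chromen-8-yl trifluoromethanesulfonate | COc1cc(OCc2ccccc2)cc(-c2cc(=O)c3c(O[Si](C)(C)C(C)(C)C)c(OC)c(OC)c(OS(=O)(=O)C(F)(F)F)c3o2)c1OC
F9 | step 8 | 2-(5-benzyloxy-2,3-dimethoxyphenyl)-5-(tert-butyldimethylsilyloxy)-6,7-dimethoxy-4H-chromen-4-one | COc1cc(OCc2ccccc2)cc(-c2cc(=O)c3c(O[Si](C)(C)C(C)(C)C)c(OC)c(OC)cc3o2)c1OC
F10 | step 9 | 2-(5-benzyloxy-2,3-dimethoxyphenyl)-5-hydroxy-6,7-dimethoxy-8-[(1-phenyl-1H-tetrazol-5-yl)oxy]-4H-chromen-4-one | COc1cc(OCc2ccccc2)cc(-c2cc(=O)c3c(O)c(OC)c(OC)c(Oc4nnnn4-c4ccccc4)c3o2)c1OC
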